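## The problem

Dihydroptychantol A (26) is an achiral 18-membered cyclophane. Four benzene rings are joined in a cycle by two diaryl ether oxygens (ring A–O–ring D and ring B–O–ring C) and two CH2CH2 bridges (ring A–ring B and ring C–ring D). There is no stereocentre, so the control problems are where the substituents sit on rings A and B and how the large ring is closed without oligomerisation. Ring A carries a free hydroxyl at C1, the oxygen leading to ring D at C4 (para), and the bridge to ring B at C5; C2, C3 and C6 carry hydrogen. Ring B carries a free hydroxyl ortho to its ether oxygen and para to its bridge, ring C is a para-phenylene and ring D a meta-phenylene. The two phenols (ring A is an easily oxidised hydroquinone mono-ether) and the four benzylic positions rule out strong oxidants late in the route. The substitution pattern of ring A is what an aryloxy(alkenyl)carbene complex of chromium, an alkyne and one CO ligand assemble. If the carbene sits on the ring D oxygen and the alkyne ends the ring B side chain, ring A and the macrocycle can form in the same step.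

## Retrosynthesis

**Protecting groups (26 ← 25 ← 24).** The ring B phenol is carried as a benzyl ether from the first ring B building block and is released last by hydrogenolysis of 25. Compound 25 comes from 24 by removal of a trimethylsilyl group at C6 of ring A. That silicon is needed only to steer the ring-forming step, and it sits ortho to a hydroxyl, where acid removes it readily.

**Ring A and the macrocycle (24 ← 23 ← 22).** Three ring A bonds are cut: C4–C5, C6–C1 and C1–C2. This leads to carbene complex 22, in which C4 is the carbene carbon on the ring D oxygen, C3 and C2 are an alkenyl group, C5 and C6 are a silyl alkyne on the ring B side chain, and C1 is a CO ligand. Cutting either diaryl ether instead would demand an activating group on an electron-rich ring, and cutting a bridge would demand a separately purchased, fully substituted ring A. The benzannulation places ether, hydroxyl and bridge by its mechanism and closes the 18-membered ring in the same event. Two choices make the forward step more reliable: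
- The alkyne carries SiMe3, so that the chain-bearing carbon bonds to the carbene carbon.
- The alkenyl group is (E)-2-(trimethylsilyl)ethenyl rather than vinyl. The parent vinyl complex polymerises, whereas the silyl complex is stable. Its silicon should migrate from C2 to the new oxygen, giving silyl ether 23, which is cleaved on work-up to 24.

**Carbene–oxygen bond (22 ← 21 + 15; 21 ← 20 ← 16 + 17).** The bond between the carbene carbon and the ring D oxygen is cut. Aryloxy carbene complexes are made by substitution of an acyloxy carbene (21) by a phenol. Complex 21 comes from acylchromate salt 20 and acetyl bromide, and 20 from (E)-(2-bromovinyl)trimethylsilane (16) and Cr(CO)6 (17) through vinyllithium 18 and lithium acylate 19. This puts the metal on the complete open-chain phenol 15 in the last step before cyclisation, so no chromium has to survive other chemistry.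

**Silyl butyne side chain (15 ← 14 ← 11 + 12; 11 ← 10).** Phenol 15 is freed from MOM ether 14 by acid, conditions under which the alkynylsilane and the benzyl ether survive. The bond between the benzylic and the propargylic CH2 of 14 is cut, giving benzylic bromide 11 and the anion 13 of 1-(trimethylsilyl)propyne (12). This adds all three carbons in one step. Bromide 11 comes from alcohol 10.

**Ring C–ring D bridge (10 ← 9 ← 8 + 4).** The CH2CH2 bridge is traced to stilbene 9, made by Wittig reaction of aldehyde 8 with phosphonium salt 4. Reduction of 9 must spare the benzyl ether, hence diimide. Salt 4 comes in three steps from 3-hydroxybenzyl alcohol (1) through MOM ether 2 and bromide 3.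

**Ring B–ring C ether (8 ← 6 + 7; 6 ← 5).** The ether is cut on the ring C side, where the para-formyl group of 4-fluorobenzaldehyde (7) activates fluoride for SNAr. Using 4-(benzyloxy)-3-hydroxybenzaldehyde (5) directly would give a dialdehyde with two indistinguishable formyl groups. Compound 5 is therefore first reduced to alcohol 6, which differentiates the two carbons by oxidation level and is the level the later bromide needs.

## Roads not taken

**Alternative 1:** The ring B–O–ring C ether is traced to an ester, the 19-membered aryl benzoate A2. Ni(cod)2 with 3,4-bis(dicyclohexylphosphino)thiophene and K3PO4 would insert zerovalent nickel into the acyl–oxygen bond, extrude CO and reductively eliminate the aryl–oxygen bond, giving dimethyl ether A1.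
- Merits: the ring is closed by macrolactonisation, a dependable reaction; the metal is catalytic; every intermediate is bench-stable. In these respects it is better than the chosen plan.
- Weak points: decarbonylative etherification is established between separate partners and works best with azine carboxylates and unhindered phenolates. Here a plain benzoate of an ortho-methoxy phenol must contract a cyclophane ring by one atom at high temperature, with CO as a catalyst poison. Ring A must be bought fully substituted, and its ether and both bridges each need their own steps. Two methyl ethers remain to be cleaved.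
- Comparison: neither key step has a close macrocyclic precedent. The chosen plan has to set against the stability and catalytic metal of this road that its one step makes a ring, closes the macrocycle and places three substituents.

**Alternative 2:** The ring B carbon–oxygen bond is cut to give bisphenol A4, with a 2,6-dibromophenol on ring B and a 2,6-dichlorophenol on ring C. Tl(NO3)3·3H2O in methanol would oxidise the dibromophenol, the ring C oxygen would add ortho, and zinc in acetic acid would give A3.
- Merits: this oxidative coupling has direct precedent for macrocyclic diaryl ethers, which the chosen key step lacks. It delivers ring B with its free ortho hydroxyl, and the remaining halogens would leave together with the benzyl group in one hydrogenolysis.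
- Weak points: four halogens must be installed on two different rings before they are joined. The choice of which phenol is oxidised rests only on bromine against chlorine. Trivalent thallium is used in stoichiometric amount and is far more toxic than a chromium carbonyl. The ring A–ring D ether still has to be made by a separate SNAr.
- Comparison: the precedent favours this road. The chosen plan sets against it a shorter sequence without halogen ballast and the construction of ring A itself.

**Alternative 3:** Ring A is represented by a cyclohexenone. Pd(PPh3)4 would ionise an allylic methyl carbonate on that ring and the tethered ring D phenol would attack the allyl terminus, giving racemic enone A5.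
- Merits: allylic etherification of phenols by zerovalent palladium is mild, catalytic and known in macrocyclisations, so the ring closure is better precedented and less strained than the chosen one.
- Weak points: A5 is a 4-aryloxy enone. Its aryloxy group is allylic and can be re-ionised by the catalyst. Loss of the phenol aromatises ring A without any oxidant and opens the macrocycle, whereas the wanted conversion into the ring A phenol is a dehydrogenation that must outrun this loss. The cyclohexenone precursor needs several steps, a stereocentre is made only to be destroyed, and attack at the correct allyl terminus must be controlled.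
- Comparison: the chosen plan has the weaker precedent for the ring closure, but the benzannulation delivers ring A aromatic and at the right oxidation level.

Key step: step 13

## Route

Assumption: stilbene 9 is carried forward as its E/Z mixture, since both isomers give 10 on reduction.
Assumption: carbonyl ligands on chromium are drawn as Cr=C=O in the SMILES strings; this is a drawing convention only.

Step 1
Reactants: 1 3-hydroxybenzyl alcohol
Product: 2 [3-(methoxymethoxy)phenyl]methanol
Conditions: NaH (1.0 equiv), THF–DMF, 0 °C; MOMCl, 0 → 23 °C
Reagents that add atoms: chloromethyl methyl ether, COCCl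
Why: Williamson-type O-alkylation; one equivalent of NaH ionises only the more acidic phenol, so the MOM group should go on the phenol and leave the benzylic alcohol free.

Step 2
Reactants: 2 [3-(methoxymethoxy)phenyl]methanol
Product: 3 1-(bromomethyl)-3-(methoxymethoxy)benzene
Conditions: CBr4, PPh3, CH2Cl2, 0 °C
Reagents that add atoms: carbon tetrabromide, BrC(Br)(Br)Br
Why: Appel reaction; the conditions are neutral, so the acid-labile MOM acetal should survive.

Step 3
Reactants: 3 1-(bromomethyl)-3-(methoxymethoxy)benzene
Product: 4 [3-(methoxymethoxy)benzyl]triphenylphosphonium bromide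
Conditions: PPh3, toluene, 90 °C
Reagents that add atoms: triphenylphosphine, c1ccc(cc1)P(c1ccccc1)c1ccccc1
Why: SN2 quaternisation of PPh3 by a benzylic bromide; the salt should precipitate from toluene.

Step 4
Reactants: 5 4-(benzyloxy)-3-hydroxybenzaldehyde
Product: 6 2-(benzyloxy)-5-(hydroxymethyl)phenol
Conditions: NaBH4, MeOH, 0 °C
Reagents that add atoms: none
Why: Borohydride reduction of an aryl aldehyde; it removes the ring B carbonyl before a second aldehyde is introduced and sets the oxidation level needed for the later bromide.

Step 5
Reactants: 6 2-(benzyloxy)-5-(hydroxymethyl)phenol; 7 4-fluorobenzaldehyde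
Product: 8 4-[2-(benzyloxy)-5-(hydroxymethyl)phenoxy]benzaldehyde
Conditions: K2CO3, DMF, 110 °C
Reagents that add atoms: none
Why: Nucleophilic aromatic substitution (SNAr) of fluoride activated by the para-formyl group; carbonate ionises the phenol but not the benzylic alcohol, so only the phenoxide should attack.

Step 6
Reactants: 8 4-[2-(benzyloxy)-5-(hydroxymethyl)phenoxy]benzaldehyde; 4 [3-(methoxymethoxy)benzyl]triphenylphosphonium bromide
Product: 9 (4-(benzyloxy)-3-{4-[2-(3-(methoxymethoxy)phenyl)ethenyl]phenoxy}phenyl)methanol (E/Z mixture)
Conditions: K2CO3, 18-crown-6, CH2Cl2, reflux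
Reagents that add atoms: none
Why: Wittig olefination with a semi-stabilised benzylic ylide under mild carbonate conditions that tolerate the free alcohol; the alkene geometry is irrelevant because the double bond is reduced next.

Step 7
Reactants: 9 stilbene alcohol (E/Z mixture)
Product: 10 (4-(benzyloxy)-3-{4-[2-(3-(methoxymethoxy)phenyl)ethyl]phenoxy}phenyl)methanol
Conditions: TsNHNH2, NaOAc, THF–H2O, reflux
Reagents that add atoms: none
Why: Diimide reduction; diimide generated from the sulfonyl hydrazide transfers H2 to the stilbene without a metal, so the benzyl ether and the benzylic C–O bonds should be untouched.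

Step 8
Reactants: 10 bibenzyl alcohol
Product: 11 1-(benzyloxy)-4-(bromomethyl)-2-{4-[2-(3-(methoxymethoxy)phenyl)ethyl]phenoxy}benzene
Conditions: CBr4, PPh3, CH2Cl2, 0 °C
Reagents that add atoms: carbon tetrabromide, BrC(Br)(Br)Br
Why: Appel reaction under neutral conditions compatible with the MOM ether; the electron-rich benzylic bromide would be used at once without storage.

Step 9
Reactants: 11 benzylic bromide; 12 trimethyl(prop-1-yn-1-yl)silane
Product: 14 {4-[4-(benzyloxy)-3-{4-[2-(3-(methoxymethoxy)phenyl)ethyl]phenoxy}phenyl]but-1-yn-1-yl}trimethylsilane, via 3-(trimethylsilyl)prop-2-ynyllithium 13 (not isolated)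
Conditions: 12, n-BuLi, THF, −78 °C; then 11, −78 → 0 °C
Reagents that add atoms: none
Why: Alkylation of a silyl-propargyl anion by a benzylic bromide (SN2); the silyl group blocks the allenyl terminus, so the propargylic carbon should form the new C–C bond and give the 1-silylbut-1-yne.

Step 10
Reactants: 14 silyl butyne MOM ether
Product: 15 3-{2-[4-(2-(benzyloxy)-5-[4-(trimethylsilyl)but-3-yn-1-yl]phenoxy)phenyl]ethyl}phenol
Conditions: 2 M HCl, MeOH–THF, 45 °C
Reagents that add atoms: none
Why: Acid-catalysed cleavage of the MOM acetal by transacetalisation to methanol; alkynylsilanes are cleaved by base or fluoride but not by dilute acid, and the benzyl ether is stable, so only the ring D phenol should be freed.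

Step 11
Reactants: 16 (E)-(2-bromovinyl)trimethylsilane; 17 hexacarbonylchromium, Cr(CO)6
Product: 20 tetramethylammonium pentacarbonyl[(2E)-3-(trimethylsilyl)prop-2-enoyl]chromate, via (E)-2-(trimethylsilyl)vinyllithium 18 (not isolated), via lithium acylchromate 19 (not isolated)
Conditions: 16, t-BuLi (2 equiv), Et2O, −78 °C; Cr(CO)6, Et2O, −78 → 23 °C; Me4NBr, H2O
Reagents that add atoms: tetramethylammonium bromide, C[N+](C)(C)C.[Br-]
Why: Fischer route to acylmetalates; bromine–lithium exchange keeps the E geometry, the vinyllithium adds to a CO ligand, and cation exchange gives a storable salt.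

Step 12
Reactants: 20 tetramethylammonium acylchromate; 15 ring D phenol
Product: 22 pentacarbonyl{[3-(2-{4-[2-(benzyloxy)-5-(4-(trimethylsilyl)but-3-yn-1-yl)phenoxy]phenyl}ethyl)phenoxy][(E)-2-(trimethylsilyl)ethenyl]carbene}chromium, via acetoxycarbene complex 21 (not isolated)
Conditions: 20 (1.5 equiv), AcBr, CH2Cl2, −40 °C; then 15, −40 → 0 °C; cold chromatography under N2
Reagents that add atoms: none
Why: O-acylation of the acylmetalate gives a strongly electrophilic acyloxycarbene, and the phenol displaces acetate by addition–elimination at the carbene carbon, the established route to aryloxy carbene complexes of chromium. Below 0 °C no CO is lost, so the tethered alkyne should not react, and the β-silyl group protects the alkenyl carbene against polymerisation and conjugate addition.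

Step 13
Reactants: 22 aryloxy(alkenyl)carbene complex
Product: 24 macrocyclic phenol carrying SiMe3 at C6 of ring A ortho to the C1 hydroxyl (ring B benzyl ether), via macrocyclic aryl trimethylsilyl ether 23 (not isolated)
Conditions: THF (0.002 M, slow addition), 60 °C; air, 23 °C; 1 M HCl, THF, 0 °C
Reagents that add atoms: none
Why: Proposed new method: thermal loss of one CO from 22 frees a site on chromium for the tethered alkyne, which inserts into the Cr=C bond with the silicon-bearing carbon next to chromium and the chain-bearing carbon (C5) bonded to the former carbene carbon (C4). CO insertion then gives a chromium-bound dienylketene whose six-electron electrocyclisation joins the ketene carbon (C1) to the silylated alkenyl carbon (C2), and a 1,3 shift of that silyl group from carbon to oxygen aromatises the dienone to silyl ether 23. The closest known reaction types are the intramolecular Dötz benzannulation of alkenylcarbene complexes with tethered alkynes to cyclophanes, the intermolecular benzannulation of aryloxy carbene complexes to diaryl ethers, and the use of trans-2-silylvinyl complexes in place of the unstable parent vinyl complex; none has been run through an aryloxy tether to an 18-membered ring. The 18-membered ring closes at the alkyne insertion, an exo-dig capture in which only C5 of the alkyne enters the large ring, and ring A closes by the thermal electrocyclisation. No stereocentre is formed. The step needs the right sense of alkyne insertion, which the bulky SiMe3 group on the alkyne secures by taking the carbon remote from the carbene carbon, and ring closure in preference to oligomerisation, which high dilution and slow addition favour because CO loss is unimolecular and the unsaturated chromium then meets its own alkyne first. Air should release the arene from chromium, and dilute acid cleaves only the O–Si bond, leaving the C6 silane of 24.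

Step 14
Reactants: 24 macrocyclic silyl phenol
Product: 25 macrocyclic phenol with ring B benzyl ether (dihydroptychantol A ring B benzyl ether)
Conditions: CF3CO2H, CH2Cl2, 0 → 23 °C
Reagents that add atoms: none
Why: Ipso-protodesilylation of an arylsilane (electrophilic aromatic substitution); the ortho hydroxyl activates the silicon-bearing carbon, and the benzyl and diaryl ethers should tolerate the acid at room temperature.

Step 15
Reactants: 25 macrocyclic phenol with ring B benzyl ether
Product: 26 dihydroptychantol A
Conditions: H2 (1 atm), 10% Pd/C, EtOAc–MeOH, 23 °C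
Reagents that add atoms: none
Why: Catalytic hydrogenolysis of a benzyl aryl ether; nothing else in 25 is reducible under these conditions.

## Compound list

1 | 3-hydroxybenzyl alcohol | OCc1cccc(O)c1 | starting material
2 | [3-(methoxymethoxy)phenyl]methanol | COCOc1cccc(CO)c1 | intermediate
3 | 1-(bromomethyl)-3-(methoxymethoxy)benzene | COCOc1cccc(CBr)c1 | intermediate
4 | [3-(methoxymethoxy)benzyl]triphenylphosphonium bromide | COCOc1cccc(C[P+](c2ccccc2)(c2ccccc2)c2ccccc2)c1.[Br-] | intermediate
5 | 4-(benzyloxy)-3-hydroxybenzaldehyde | O=Cc1ccc(OCc2ccccc2)c(O)c1 | starting material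
6 | 2-(benzyloxy)-5-(hydroxymethyl)phenol | OCc1ccc(OCc2ccccc2)c(O)c1 | intermediate
7 | 4-fluorobenzaldehyde | O=Cc1ccc(F)cc1 | starting material
8 | 4-[2-(benzyloxy)-5-(hydroxymethyl)phenoxy]benzaldehyde | O=Cc1ccc(Oc2cc(CO)ccc2OCc2ccccc2)cc1 | intermediate
9 | (4-(benzyloxy)-3-{4-[2-(3-(methoxymethoxy)phenyl)ethenyl]phenoxy}phenyl)methanol, E/Z mixture | COCOc1cccc(C=Cc2ccc(Oc3cc(CO)ccc3OCc3ccccc3)cc2)c1 | intermediate
10 | (4-(benzyloxy)-3-{4-[2-(3-(methoxymethoxy)phenyl)ethyl]phenoxy}phenyl)methanol | COCOc1cccc(CCc2ccc(Oc3cc(CO)ccc3OCc3ccccc3)cc2)c1 | intermediate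
11 | 1-(benzyloxy)-4-(bromomethyl)-2-{4-[2-(3-(methoxymethoxy)phenyl)ethyl]phenoxy}benzene | COCOc1cccc(CCc2ccc(Oc3cc(CBr)ccc3OCc3ccccc3)cc2)c1 | intermediate
12 | trimethyl(prop-1-yn-1-yl)silane | CC#C[Si](C)(C)C | starting material
13 | 3-(trimethylsilyl)prop-2-ynyllithium | [Li]CC#C[Si](C)(C)C | intermediate
14 | {4-[4-(benzyloxy)-3-{4-[2-(3-(methoxymethoxy)phenyl)ethyl]phenoxy}phenyl]but-1-yn-1-yl}trimethylsilane | COCOc1cccc(CCc2ccc(Oc3cc(CCC#C[Si](C)(C)C)ccc3OCc3ccccc3)cc2)c1 | intermediate
15 | 3-{2-[4-(2-(benzyloxy)-5-[4-(trimethylsilyl)but-3-yn-1-yl]phenoxy)phenyl]ethyl}phenol | Oc1cccc(CCc2ccc(Oc3cc(CCC#C[Si](C)(C)C)ccc3OCc3ccccc3)cc2)c1 | intermediate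
16 | (E)-(2-bromovinyl)trimethylsilane | C[Si](C)(C)/C=C/Br | starting material
17 | hexacarbonylchromium, Cr(CO)6 | O=C=[Cr](=C=O)(=C=O)(=C=O)(=C=O)=C=O | starting material
18 | (E)-2-(trimethylsilyl)vinyllithium | [Li]/C=C/[Si](C)(C)C | intermediate
19 | lithium pentacarbonyl[(2E)-3-(trimethylsilyl)prop-2-enoyl]chromate | [Li+].[O-]C(/C=C/[Si](C)(C)C)=[Cr](=C=O)(=C=O)(=C=O)(=C=O)=C=O | intermediate
20 | tetramethylammonium pentacarbonyl[(2E)-3-(trimethylsilyl)prop-2-enoyl]chromate | C[N+](C)(C)C.[O-]C(/C=C/[Si](C)(C)C)=[Cr](=C=O)(=C=O)(=C=O)(=C=O)=C=O | intermediate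
21 | pentacarbonyl{acetoxy[(E)-2-(trimethylsilyl)ethenyl]carbene}chromium | CC(=O)OC(/C=C/[Si](C)(C)C)=[Cr](=C=O)(=C=O)(=C=O)(=C=O)=C=O | intermediate
22 | pentacarbonyl{[3-(2-{4-[2-(benzyloxy)-5-(4-(trimethylsilyl)but-3-yn-1-yl)phenoxy]phenyl}ethyl)phenoxy][(E)-2-(trimethylsilyl)ethenyl]carbene}chromium | C[Si](C)(C)/C=C/C(=[Cr](=C=O)(=C=O)(=C=O)(=C=O)=C=O)Oc1cccc(CCc2ccc(Oc3cc(CCC#C[Si](C)(C)C)ccc3OCc3ccccc3)cc2)c1 | intermediate
23 | macrocyclic aryl trimethylsilyl ether: ring A C1–OSiMe3, C6–SiMe3; ring B benzyl ether | C[Si](C)(C)Oc1ccc2c(c1[Si](C)(C)C)CCc1ccc(OCc3ccccc3)c(c1)Oc1ccc(cc1)CCc1cccc(c1)O2 | intermediate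
24 | macrocyclic phenol: ring A C1–OH, C6–SiMe3; ring B benzyl ether | Oc1ccc2c(c1[Si](C)(C)C)CCc1ccc(OCc3ccccc3)c(c1)Oc1ccc(cc1)CCc1cccc(c1)O2 | intermediate
25 | dihydroptychantol A ring B benzyl ether | Oc1ccc2c(c1)CCc1ccc(OCc3ccccc3)c(c1)Oc1ccc(cc1)CCc1cccc(c1)O2 | intermediate
26 | dihydroptychantol A | Oc1ccc2c(c1)CCc1ccc(O)c(c1)Oc1ccc(cc1)CCc1cccc(c1)O2 | target

## Step count and risk

Total: 15 steps. Longest linear sequence: 12 steps, from 1 through steps 1, 2, 3, 6, 7, 8, 9, 10, 12, 13, 14 and 15.

**Step 13 (key step, proposed new method).**
- Most likely failures: capture of the alkyne of a second molecule after CO loss, which would give oligomers; arrest at the silyl-stabilised ketene before electrocyclisation; alkyne insertion in the reverse sense under the constraint of the tether.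
- Fallback with known chemistry, from 10 to 26: the chromium chemistry is abandoned and the ring is closed by carbonyl coupling. Alcohol 10 would be oxidised with MnO2 in CH2Cl2 to 4-(benzyloxy)-3-{4-[2-(3-(methoxymethoxy)phenyl)ethyl]phenoxy}benzaldehyde F1. HCl in MeOH–THF would free the ring D phenol, giving 4-(benzyloxy)-3-{4-[2-(3-hydroxyphenyl)ethyl]phenoxy}benzaldehyde F2. SNAr of F2 on commercial 5-(benzyloxy)-2-fluorobenzaldehyde (K2CO3, DMF, 130 °C) would give the ring A/ring B dialdehyde F3. Intramolecular McMurry coupling (TiCl4, Zn, THF, reflux, high dilution) would close the 18-membered ring as the macrocyclic stilbene bis(benzyl ether) F4. Hydrogen over Pd/C would saturate the alkene and remove both benzyl groups, arriving at 26.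

**Step 12.**
- Most likely failures: transfer of the acetyl group to the phenol oxygen in place of substitution at the carbene carbon; thermal decay of the acyloxycarbene before the weakly nucleophilic phenol has reacted; loss of the sensitive product on purification.
- Fallback, from 11 to 26: ring A is brought in ready-made and the ring A–ring D ether is closed last by copper catalysis. Bromide 11 and PPh3 would give the ring B benzylic phosphonium bromide F5. Wittig reaction with commercial 5-(benzyloxy)-2-bromobenzaldehyde would give the ring A bromo stilbene F6. Diimide would reduce it to the bibenzyl bromide F7, and HCl in MeOH–THF would free the seco bromo phenol F8. Intramolecular Ullmann etherification (CuI, N,N-dimethylglycine, Cs2CO3, dioxane, 100 °C, high dilution) would give the macrocyclic bis(benzyl ether) F9, and hydrogenolysis over Pd/C would give 26.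

**Step 9.**
- Most likely failures: reaction of the ambident anion through its allenyl terminus; halogen–metal exchange or electron transfer at the electron-rich benzylic bromide leading to homocoupling; decomposition of the bromide before use.
- Fallback, from 11 to 14: the three carbons are added as one plus two with a non-ambident nucleophile. Lithioacetonitrile (MeCN, n-BuLi, THF, −78 °C) would alkylate 11 to the 3-arylpropanenitrile F10. DIBAL-H at −78 °C would give the 3-arylpropanal F11. The Ohira–Bestmann reagent (dimethyl (1-diazo-2-oxopropyl)phosphonate, K2CO3, MeOH) would give the terminal but-3-ynyl arene F12. Deprotonation with n-BuLi and quenching with Me3SiCl would give 14.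

**Step 5.**
- Most likely failures: competing arylation of the benzylic oxygen at high temperature, and hydride transfer between the benzylic alkoxide and the aldehyde.
- Fallback, from 5 to 8: the two carbonyl carbons are told apart by oxidation level instead of by prior reduction. SNAr of 5 on 4-fluorobenzonitrile (K2CO3, DMF, 100 °C) would give 4-[2-(benzyloxy)-5-formylphenoxy]benzonitrile F13. NaBH4 would reduce only the aldehyde, giving 4-[2-(benzyloxy)-5-(hydroxymethyl)phenoxy]benzonitrile F14. DIBAL-H (2.2 equiv, CH2Cl2, −78 °C, acidic work-up) would convert the nitrile into the aldehyde, giving 8.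

## Further compounds

F1 | step 13 | 4-(benzyloxy)-3-{4-[2-(3-(methoxymethoxy)phenyl)ethyl]phenoxy}benzaldehyde | COCOc1cccc(CCc2ccc(Oc3cc(C=O)ccc3OCc3ccccc3)cc2)c1
F2 | step 13 | 4-(benzyloxy)-3-{4-[2-(3-hydroxyphenyl)ethyl]phenoxy}benzaldehyde | Oc1cccc(CCc2ccc(Oc3cc(C=O)ccc3OCc3ccccc3)cc2)c1
F3 | step 13 | 5-(benzyloxy)-2-{3-[2-(4-(2-(benzyloxy)-5-formylphenoxy)phenyl)ethyl]phenoxy}benzaldehyde | O=Cc1cc(OCc2ccccc2)ccc1Oc1cccc(CCc2ccc(Oc3cc(C=O)ccc3OCc3ccccc3)cc2)c1
F4 | step 13 | macrocyclic stilbene (ring A–ring B bridge CH=CH), bis(benzyl ether), E/Z not fixed | O(Cc1ccccc1)c1ccc2c(c1)C=Cc1ccc(OCc3ccccc3)c(c1)Oc1ccc(cc1)CCc1cccc(c1)O2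
F5 | step 12 | (4-(benzyloxy)-3-{4-[2-(3-(methoxymethoxy)phenyl)ethyl]phenoxy}benzyl)triphenylphosphonium bromide | COCOc1cccc(CCc2ccc(Oc3cc(C[P+](c4ccccc4)(c4ccccc4)c4ccccc4)ccc3OCc3ccccc3)cc2)c1.[Br-]
F6 | step 12 | ring A bromo stilbene with ring D MOM ether, E/Z mixture | COCOc1cccc(CCc2ccc(Oc3cc(C=Cc4cc(OCc5ccccc5)ccc4Br)ccc3OCc3ccccc3)cc2)c1
F7 | step 12 | ring A bromo bibenzyl with ring D MOM ether | COCOc1cccc(CCc2ccc(Oc3cc(CCc4cc(OCc5ccccc5)ccc4Br)ccc3OCc3ccccc3)cc2)c1
F8 | step 12 | seco bromo phenol (ring D OH, ring A Br) | Oc1cccc(CCc2ccc(Oc3cc(CCc4cc(OCc5ccccc5)ccc4Br)ccc3OCc3ccccc3)cc2)c1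
F9 | step 12 | dihydroptychantol A bis(benzyl ether) | O(Cc1ccccc1)c1ccc2c(c1)CCc1ccc(OCc3ccccc3)c(c1)Oc1ccc(cc1)CCc1cccc(c1)O2
F10 | step 9 | 3-[4-(benzyloxy)-3-{4-[2-(3-(methoxymethoxy)phenyl)ethyl]phenoxy}phenyl]propanenitrile | COCOc1cccc(CCc2ccc(Oc3cc(CCC#N)ccc3OCc3ccccc3)cc2)c1
F11 | step 9 | 3-[4-(benzyloxy)-3-{4-[2-(3-(methoxymethoxy)phenyl)ethyl]phenoxy}phenyl]propanal | COCOc1cccc(CCc2ccc(Oc3cc(CCC=O)ccc3OCc3ccccc3)cc2)c1
F12 | step 9 | 1-(benzyloxy)-4-(but-3-yn-1-yl)-2-{4-[2-(3-(methoxymethoxy)phenyl)ethyl]phenoxy}benzene | COCOc1cccc(CCc2ccc(Oc3cc(CCC#C)ccc3OCc3ccccc3)cc2)c1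
F13 | step 5 | 4-[2-(benzyloxy)-5-formylphenoxy]benzonitrile | N#Cc1ccc(Oc2cc(C=O)ccc2OCc2ccccc2)cc1
F14 | step 5 | 4-[2-(benzyloxy)-5-(hydroxymethyl)phenoxy]benzonitrile | N#Cc1ccc(Oc2cc(CO)ccc2OCc2ccccc2)cc1
A1 | alternative 1 | dihydroptychantol A dimethyl ether | COc1ccc2c(c1)CCc1ccc(OC)c(c1)Oc1ccc(cc1)CCc1cccc(c1)O2
A2 | alternative 1 | 19-membered aryl benzoate (ring C carboxylate on the ring B oxygen), dimethyl ether | COc1ccc2c(c1)CCc1ccc(OC)c(c1)OC(=O)c1ccc(cc1)CCc1cccc(c1)O2
A3 | alternative 2 | macrocyclic diaryl ether with Br on ring B and two Cl on ring C, ring A benzyl ether | O(Cc1ccccc1)c1ccc2c(c1)CCc1cc(Br)c(O)c(c1)Oc1c(Cl)cc(cc1Cl)CCc1cccc(c1)O2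
A4 | alternative 2 | seco bisphenol with 2,6-dibromophenol (ring B) and 2,6-dichlorophenol (ring C), ring A benzyl ether | O(Cc1ccccc1)c1ccc(Oc2cccc(CCc3cc(Cl)c(O)c(Cl)c3)c2)c(c1)CCc1cc(Br)c(O)c(Br)c1
A5 | alternative 3 | macrocyclic 4-aryloxy-3-alkylcyclohex-2-enone, ring B methyl ether (racemic) | O=C1C=C2C(CC1)Oc1cccc(c1)CCc1ccc(cc1)Oc1cc(ccc1OC)CC2
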